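**Retrosynthetic overview**

- The target consists of two trans-2,3-diaryl-2,3-dihydrobenzofurans: unit 1 (unprimed, benzo ring A) and unit 2 (primed, benzo ring B), joined C3–C6'. The strategy rests on C3a' of ring B, which carries C3' and sits between C4' (OH) and C7a' (O1'). Ring B is therefore carried as a cyclohexane-1,3-dione whose C2 is that carbon.
- Unit 2: C3'–C3a' and O1'–C2' are formed together by annulation of a 2-diazo-1,3-dione carbene with an (E)-stilbene under a chiral dirhodium carboxylate; ring B is aromatised afterwards. The ester at C6' is the handle for unit 1.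
- Unit 1: the C3–C3a bond comes from acylation of a ring-A aryllithium; the furan ring (C2–C3 and O1–C2) comes from [4+1] annulation of the ring-A o-quinone methide with a chiral 4-methoxybenzyl sulfonium ylide.
- All eight phenols are carried as methyl ethers and freed in the last step.
- Ring order: unit 2 dihydrofuran ring (step 3), ring B aromatised (step 4), unit 1 dihydrofuran ring (step 13); ring A and the four pendant aryl rings are bought.

Key step: step 3

Assumption: the sense of induction of neither chiral reagent is known for these substrates, so Rh2(S-PTTL)4 is written and the mirror-image reagent would be used if the opposite sense is found; the enantiomer of sulfide 19 (taken as commercial, like dione 1) that leads to 24 is chosen by trial.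

**Route**

Step 1
Reactants: 1 methyl 3,5-dioxocyclohexane-1-carboxylate
Product: 2 methyl 4-diazo-3,5-dioxocyclohexane-1-carboxylate
Conditions: p-ABSA, Et3N, MeCN, 0 °C → rt
Reagents that add atoms: 4-acetamidobenzenesulfonyl azide (p-ABSA), CC(=O)Nc1ccc(cc1)S(=O)(=O)N=[N+]=[N-]
Why: Regitz diazo transfer, in which the enolate of the cyclic 1,3-dione attacks the sulfonyl azide and the adduct collapses to the 2-diazo-1,3-dione and the sulfonamide.

Step 2
Reactants: 3 2,4-dimethoxybenzaldehyde; 4 diethyl (3,5-dimethoxybenzyl)phosphonate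
Product: 5 (E)-2,4,3',5'-tetramethoxystilbene
Conditions: KOtBu, THF, 0 °C → rt
Reagents that add atoms: none
Why: Horner–Wadsworth–Emmons olefination of an aryl aldehyde with a benzylphosphonate anion, which should give the (E)-alkene through the reversible, anti-selective addition.

Step 3
Reactants: 2 methyl 4-diazo-3,5-dioxocyclohexane-1-carboxylate; 5 (E)-2,4,3',5'-tetramethoxystilbene
Product: 6 methyl (2R,3R)-2-(2,4-dimethoxyphenyl)-3-(3,5-dimethoxyphenyl)-4-oxo-2,3,4,5,6,7-hexahydro-1-benzofuran-6-carboxylate (both C6 epimers)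
Conditions: Rh2(S-PTTL)4 (dirhodium tetrakis[N-phthaloyl-(S)-tert-leucinate], 2 mol%), 5 (2 equiv), slow addition of 2, PhF, 4 Å MS, 25–40 °C
Reagents that add atoms: none
Why: Proposed new method: the dirhodium carboxylate should convert 2 into an electrophilic acceptor/acceptor carbene, which is attacked by the alkene carbon of 5 that bears the 3,5-dimethoxyphenyl ring, because only this mode places the developing cation next to the 2,4-dimethoxyphenyl ring, whose ortho and para methoxy groups stabilise it. The dione enolate oxygen then captures the benzylic cation (5-exo-trig closure of the zwitterion), so that C3–C3a and O1–C2 are formed and the dihydrofuran ring is closed on the only carbon that lies between the two ring oxygens. The closest known reaction is the racemic dirhodium tetracarboxylate-catalysed formal [3+2] annulation of cyclic 2-diazo-1,3-diones with enol ethers and electron-rich styrenes; useful asymmetric induction on a 1,2-diarylethene has no precedent. C3 is set in the C–C bond-forming event, in which the tert-leucinate ligand wall must distinguish the two faces of the stilbene carbon while the carbene is still rhodium-bound; C2 is then set by the substrate, the freely rotating cation closing anti to the C3 aryl group (trans). The step needs regioselectivity (secured by the ortho/para versus meta methoxy pattern of the two aryl rings), chemoselectivity for the alkene over the methoxyarene C–H bonds (secured by the enol-ether-like nucleophilicity of the 2,4-dimethoxystyrene π bond) and enantioselectivity (catalyst, unproven).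

Step 4
Reactants: 6 methyl (2R,3R)-2-(2,4-dimethoxyphenyl)-3-(3,5-dimethoxyphenyl)-4-oxo-2,3,4,5,6,7-hexahydro-1-benzofuran-6-carboxylate
Product: 8 methyl (2R,3R)-2-(2,4-dimethoxyphenyl)-3-(3,5-dimethoxyphenyl)-4-hydroxy-2,3-dihydro-1-benzofuran-6-carboxylate, via lithium enolate 7 (not isolated)
Conditions: LiN(iPr)2 (LDA), THF, −78 °C; then PhS(Cl)=NtBu, −78 °C → rt; aq NH4Cl
Reagents that add atoms: none
Why: Mukaiyama dehydrogenation, in which the kinetic C5 enolate of the vinylogous ester is sulfinimidoylated and undergoes syn elimination at low temperature to a cyclohexadienone that tautomerises to the phenol; the basic, non-oxidising conditions should spare the acid-labile C2–O bond and the electron-rich arenes, and both C6 epimers converge.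

Step 5
Reactants: 8 methyl (2R,3R)-2-(2,4-dimethoxyphenyl)-3-(3,5-dimethoxyphenyl)-4-hydroxy-2,3-dihydro-1-benzofuran-6-carboxylate
Product: 9 methyl (2R,3R)-2-(2,4-dimethoxyphenyl)-3-(3,5-dimethoxyphenyl)-4-methoxy-2,3-dihydro-1-benzofuran-6-carboxylate
Conditions: MeI, K2CO3, acetone, 40 °C
Reagents that add atoms: iodomethane, CI
Why: Williamson O-methylation of the phenoxide, which masks the C4' hydroxyl before the organometallic steps.

Step 6
Reactants: 9 methyl (2R,3R)-2-(2,4-dimethoxyphenyl)-3-(3,5-dimethoxyphenyl)-4-methoxy-2,3-dihydro-1-benzofuran-6-carboxylate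
Product: 10 (2R,3R)-2-(2,4-dimethoxyphenyl)-3-(3,5-dimethoxyphenyl)-N,4-dimethoxy-N-methyl-2,3-dihydro-1-benzofuran-6-carboxamide
Conditions: MeNH(OMe)·HCl, iPrMgCl, THF, −20 → 0 °C
Reagents that add atoms: N,O-dimethylhydroxylamine hydrochloride, CNOC.Cl
Why: direct aminolysis of the ester by the chloromagnesium amide of N,O-dimethylhydroxylamine (Weinreb amide formation) stops at the amide and gives an acyl donor that cannot add twice.

Step 7
Reactants: 11 4-bromo-3,5-dimethoxybenzaldehyde; 12 diethyl (4-methoxybenzyl)phosphonate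
Product: 13 2-bromo-1,3-dimethoxy-5-[(E)-2-(4-methoxyphenyl)ethenyl]benzene
Conditions: KOtBu, THF, 0 °C → rt
Reagents that add atoms: none
Why: Horner–Wadsworth–Emmons olefination as in step 2, (E)-selective and inert towards the aryl bromide.

Step 8
Reactants: 13 2-bromo-1,3-dimethoxy-5-[(E)-2-(4-methoxyphenyl)ethenyl]benzene; 10 (2R,3R)-2-(2,4-dimethoxyphenyl)-3-(3,5-dimethoxyphenyl)-N,4-dimethoxy-N-methyl-2,3-dihydro-1-benzofuran-6-carboxamide
Product: 15 [(2R,3R)-2-(2,4-dimethoxyphenyl)-3-(3,5-dimethoxyphenyl)-4-methoxy-2,3-dihydro-1-benzofuran-6-yl]{2,6-dimethoxy-4-[(E)-2-(4-methoxyphenyl)ethenyl]phenyl}methanone, via aryllithium 14 (not isolated)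
Conditions: 13 (1.5 equiv), n-BuLi, THF, −78 °C; then 10, −78 → 0 °C; aq NH4Cl
Reagents that add atoms: none
Why: bromine–lithium exchange at −78 °C should outrun carbolithiation of the stilbene, and the 2,6-dimethoxyaryllithium adds once to the Weinreb amide because the chelated tetrahedral intermediate releases the ketone only on work-up (Weinreb ketone synthesis), forming the future C3–C3a bond.

Step 9
Reactants: 15 [(2R,3R)-2-(2,4-dimethoxyphenyl)-3-(3,5-dimethoxyphenyl)-4-methoxy-2,3-dihydro-1-benzofuran-6-yl]{2,6-dimethoxy-4-[(E)-2-(4-methoxyphenyl)ethenyl]phenyl}methanone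
Product: 16 [(2R,3R)-2-(2,4-dimethoxyphenyl)-3-(3,5-dimethoxyphenyl)-4-methoxy-2,3-dihydro-1-benzofuran-6-yl]{2-hydroxy-6-methoxy-4-[(E)-2-(4-methoxyphenyl)ethenyl]phenyl}methanone
Conditions: BCl3 (1.5 equiv), CH2Cl2, −78 → 0 °C; then H2O
Reagents that add atoms: none
Why: chelation-controlled mono-demethylation, in which BCl3 bound to the ketone oxygen cleaves only a methoxy group ortho to the carbonyl and the resulting chelated aryloxyborane protects the second ortho methoxy group, while the other seven ethers have no carbonyl neighbour.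

Step 10
Reactants: 16 [(2R,3R)-2-(2,4-dimethoxyphenyl)-3-(3,5-dimethoxyphenyl)-4-methoxy-2,3-dihydro-1-benzofuran-6-yl]{2-hydroxy-6-methoxy-4-[(E)-2-(4-methoxyphenyl)ethenyl]phenyl}methanone
Product: 17 2-{[(2R,3R)-2-(2,4-dimethoxyphenyl)-3-(3,5-dimethoxyphenyl)-4-methoxy-2,3-dihydro-1-benzofuran-6-yl](hydroxy)methyl}-3-methoxy-5-[(E)-2-(4-methoxyphenyl)ethenyl]phenol (both carbinol epimers)
Conditions: NaBH4, THF/MeOH, 0 °C
Reagents that add atoms: none
Why: borohydride reduction of the diaryl ketone to the o-hydroxybenzhydrol, whose carbinol configuration is irrelevant because this carbon becomes planar in step 13.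

Step 11
Reactants: 17 2-{[(2R,3R)-2-(2,4-dimethoxyphenyl)-3-(3,5-dimethoxyphenyl)-4-methoxy-2,3-dihydro-1-benzofuran-6-yl](hydroxy)methyl}-3-methoxy-5-[(E)-2-(4-methoxyphenyl)ethenyl]phenol
Product: 18 2-{[(2R,3R)-2-(2,4-dimethoxyphenyl)-3-(3,5-dimethoxyphenyl)-4-methoxy-2,3-dihydro-1-benzofuran-6-yl](4-methylbenzenesulfonyl)methyl}-3-methoxy-5-[(E)-2-(4-methoxyphenyl)ethenyl]phenol (both epimers)
Conditions: p-TolSO2H (3 equiv), CH2Cl2, rt
Reagents that add atoms: 4-methylbenzenesulfinic acid, Cc1ccc(cc1)S(=O)O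
Why: the doubly activated benzhydrol ionises under the mild acid to the o-quinone methide/benzylic cation, and S-attack of the sulfinate gives the sulfone, a storable precursor from which base regenerates the o-quinone methide.

Step 12
Reactants: 19 4,7,7-trimethyl-6-thiabicyclo[3.2.1]octane (isothiocineole); 20 4-methoxybenzyl bromide
Product: 21 exo-6-(4-methoxybenzyl)-4,7,7-trimethyl-6-thiabicyclo[3.2.1]octan-6-ium trifluoromethanesulfonate
Conditions: LiOTf, CH2Cl2/H2O, rt
Reagents that add atoms: lithium trifluoromethanesulfonate, [Li+].[O-]S(=O)(=O)C(F)(F)F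
Why: SN2 S-alkylation of the thioether on its less hindered exo lone pair, driven by exchange of bromide for the non-nucleophilic triflate, should give a single sulfonium diastereomer.

Step 13
Reactants: 18 2-{[(2R,3R)-2-(2,4-dimethoxyphenyl)-3-(3,5-dimethoxyphenyl)-4-methoxy-2,3-dihydro-1-benzofuran-6-yl](4-methylbenzenesulfonyl)methyl}-3-methoxy-5-[(E)-2-(4-methoxyphenyl)ethenyl]phenol; 21 exo-6-(4-methoxybenzyl)-4,7,7-trimethyl-6-thiabicyclo[3.2.1]octan-6-ium trifluoromethanesulfonate
Product: 24 (2R,3R)-3-[(2R,3R)-2-(2,4-dimethoxyphenyl)-3-(3,5-dimethoxyphenyl)-4-methoxy-2,3-dihydro-1-benzofuran-6-yl]-4-methoxy-2-(4-methoxyphenyl)-6-[(E)-2-(4-methoxyphenyl)ethenyl]-2,3-dihydro-1-benzofuran, via o-quinone methide 22 (not isolated), via sulfonium ylide 23 (not isolated)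
Conditions: 21 (1.5 equiv, the enantiomer that delivers the drawn configuration of 24), Cs2CO3 (3 equiv), CH2Cl2/MeCN, −20 °C → rt
Reagents that add atoms: none
Why: Proposed new method: Cs2CO3 deprotonates the phenol of 18, which expels sulfinate to give the ring-A o-quinone methide, and deprotonates 21 to the semi-stabilised ylide; conjugate addition of the ylide carbon to the exocyclic methide carbon forms C2–C3 and rearomatises ring A to a phenoxide, which displaces the sulfide from C2 with inversion (5-exo-tet), the anti arrangement of the two aryl groups in the addition leading to the trans ring. The bicyclic sulfide is expected to fix the conformation and the reacting face of the ylide as it does in benzylidene transfer to aldehydes, imines and enones, so that C3 and C2 are set by the reagent and not by the remote stereocentres of unit 2, which cannot bias the planar methide. The closest known reactions are the base-mediated [4+1] annulation of o-quinone methides from 2-(1-tosylalkyl)phenols with sulfonium ylides to trans-2,3-dihydrobenzofurans and the asymmetric epoxidation and cyclopropanation with chiral benzylsulfonium ylides.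

Step 14
Reactants: 24 (2R,3R)-3-[(2R,3R)-2-(2,4-dimethoxyphenyl)-3-(3,5-dimethoxyphenyl)-4-methoxy-2,3-dihydro-1-benzofuran-6-yl]-4-methoxy-2-(4-methoxyphenyl)-6-[(E)-2-(4-methoxyphenyl)ethenyl]-2,3-dihydro-1-benzofuran
Product: 25 (2R,3R)-3-[(2R,3R)-2-(2,4-dihydroxyphenyl)-3-(3,5-dihydroxyphenyl)-4-hydroxy-2,3-dihydro-1-benzofuran-6-yl]-2-(4-hydroxyphenyl)-6-[(E)-2-(4-hydroxyphenyl)ethenyl]-2,3-dihydro-1-benzofuran-4-ol (CNP0118407.2)
Conditions: BBr3 (excess), CH2Cl2, −78 °C → rt; then H2O
Reagents that add atoms: none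
Why: Lewis-acid ether cleavage, in which bromide attacks the O-methyl carbon of each boron-complexed aryl methyl ether, should free all eight phenols without involving the four C–H stereocentres or the (E)-alkene.

**Compound list**

1 | methyl 3,5-dioxocyclohexane-1-carboxylate | COC(=O)C1CC(=O)CC(=O)C1 | starting material
2 | methyl 4-diazo-3,5-dioxocyclohexane-1-carboxylate | COC(=O)C1CC(=O)C(=[N+]=[N-])C(=O)C1 | intermediate
3 | 2,4-dimethoxybenzaldehyde | COc1ccc(C=O)c(OC)c1 | starting material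
4 | diethyl (3,5-dimethoxybenzyl)phosphonate | CCOP(=O)(Cc1cc(OC)cc(OC)c1)OCC | starting material
5 | (E)-2,4,3',5'-tetramethoxystilbene | COc1ccc(/C=C/c2cc(OC)cc(OC)c2)c(OC)c1 | intermediate
6 | methyl (2R,3R)-2-(2,4-dimethoxyphenyl)-3-(3,5-dimethoxyphenyl)-4-oxo-2,3,4,5,6,7-hexahydro-1-benzofuran-6-carboxylate (C6 epimers) | COC(=O)C1CC(=O)C2=C(C1)O[C@@H](c1ccc(OC)cc1OC)[C@@H]2c1cc(OC)cc(OC)c1 | intermediate
7 | lithium C4–C5 enolate of 6 | COC(=O)C1C=C([O-])C2=C(C1)O[C@@H](c1ccc(OC)cc1OC)[C@@H]2c1cc(OC)cc(OC)c1.[Li+] | intermediate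
8 | methyl (2R,3R)-2-(2,4-dimethoxyphenyl)-3-(3,5-dimethoxyphenyl)-4-hydroxy-2,3-dihydro-1-benzofuran-6-carboxylate | COC(=O)c1cc(O)c2c(c1)O[C@@H](c1ccc(OC)cc1OC)[C@@H]2c1cc(OC)cc(OC)c1 | intermediate
9 | methyl (2R,3R)-2-(2,4-dimethoxyphenyl)-3-(3,5-dimethoxyphenyl)-4-methoxy-2,3-dihydro-1-benzofuran-6-carboxylate | COC(=O)c1cc(OC)c2c(c1)O[C@@H](c1ccc(OC)cc1OC)[C@@H]2c1cc(OC)cc(OC)c1 | intermediate
10 | (2R,3R)-2-(2,4-dimethoxyphenyl)-3-(3,5-dimethoxyphenyl)-N,4-dimethoxy-N-methyl-2,3-dihydro-1-benzofuran-6-carboxamide | CON(C)C(=O)c1cc(OC)c2c(c1)O[C@@H](c1ccc(OC)cc1OC)[C@@H]2c1cc(OC)cc(OC)c1 | intermediate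
11 | 4-bromo-3,5-dimethoxybenzaldehyde | COc1cc(C=O)cc(OC)c1Br | starting material
12 | diethyl (4-methoxybenzyl)phosphonate | CCOP(=O)(Cc1ccc(OC)cc1)OCC | starting material
13 | 2-bromo-1,3-dimethoxy-5-[(E)-2-(4-methoxyphenyl)ethenyl]benzene | COc1ccc(/C=C/c2cc(OC)c(Br)c(OC)c2)cc1 | intermediate
14 | {2,6-dimethoxy-4-[(E)-2-(4-methoxyphenyl)ethenyl]phenyl}lithium | COc1ccc(/C=C/c2cc(OC)c([Li])c(OC)c2)cc1 | intermediate
15 | [(2R,3R)-2-(2,4-dimethoxyphenyl)-3-(3,5-dimethoxyphenyl)-4-methoxy-2,3-dihydro-1-benzofuran-6-yl]{2,6-dimethoxy-4-[(E)-2-(4-methoxyphenyl)ethenyl]phenyl}methanone | COc1ccc(/C=C/c2cc(OC)c(C(=O)c3cc(OC)c4c(c3)O[C@@H](c3ccc(OC)cc3OC)[C@@H]4c3cc(OC)cc(OC)c3)c(OC)c2)cc1 | intermediate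
16 | [(2R,3R)-2-(2,4-dimethoxyphenyl)-3-(3,5-dimethoxyphenyl)-4-methoxy-2,3-dihydro-1-benzofuran-6-yl]{2-hydroxy-6-methoxy-4-[(E)-2-(4-methoxyphenyl)ethenyl]phenyl}methanone | COc1ccc(/C=C/c2cc(O)c(C(=O)c3cc(OC)c4c(c3)O[C@@H](c3ccc(OC)cc3OC)[C@@H]4c3cc(OC)cc(OC)c3)c(OC)c2)cc1 | intermediate
17 | 2-{[(2R,3R)-2-(2,4-dimethoxyphenyl)-3-(3,5-dimethoxyphenyl)-4-methoxy-2,3-dihydro-1-benzofuran-6-yl](hydroxy)methyl}-3-methoxy-5-[(E)-2-(4-methoxyphenyl)ethenyl]phenol (carbinol epimers) | COc1ccc(/C=C/c2cc(O)c(C(O)c3cc(OC)c4c(c3)O[C@@H](c3ccc(OC)cc3OC)[C@@H]4c3cc(OC)cc(OC)c3)c(OC)c2)cc1 | intermediate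
18 | 2-{[(2R,3R)-2-(2,4-dimethoxyphenyl)-3-(3,5-dimethoxyphenyl)-4-methoxy-2,3-dihydro-1-benzofuran-6-yl](4-methylbenzenesulfonyl)methyl}-3-methoxy-5-[(E)-2-(4-methoxyphenyl)ethenyl]phenol (epimers at the sulfonyl carbon) | COc1ccc(/C=C/c2cc(O)c(C(c3cc(OC)c4c(c3)O[C@@H](c3ccc(OC)cc3OC)[C@@H]4c3cc(OC)cc(OC)c3)S(=O)(=O)c3ccc(C)cc3)c(OC)c2)cc1 | intermediate
19 | 4,7,7-trimethyl-6-thiabicyclo[3.2.1]octane (isothiocineole; one enantiomer, stereochemistry not shown here or in 21 and 23) | CC1CCC2CC1SC2(C)C | starting material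
20 | 4-methoxybenzyl bromide | COc1ccc(CBr)cc1 | starting material
21 | exo-6-(4-methoxybenzyl)-4,7,7-trimethyl-6-thiabicyclo[3.2.1]octan-6-ium trifluoromethanesulfonate | CC1CCC2CC1[S+](Cc1ccc(OC)cc1)C2(C)C.[O-]S(=O)(=O)C(F)(F)F | intermediate
22 | 6-{[(2R,3R)-2-(2,4-dimethoxyphenyl)-3-(3,5-dimethoxyphenyl)-4-methoxy-2,3-dihydro-1-benzofuran-6-yl]methylidene}-5-methoxy-3-[(E)-2-(4-methoxyphenyl)ethenyl]cyclohexa-2,4-dien-1-one (o-quinone methide) | COc1ccc(/C=C/C2=CC(=O)C(=Cc3cc(OC)c4c(c3)O[C@@H](c3ccc(OC)cc3OC)[C@@H]4c3cc(OC)cc(OC)c3)C(OC)=C2)cc1 | intermediate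
23 | (4-methoxyphenyl)methanide ylide of sulfonium 21 | CC1CCC2CC1[S+]([CH-]c1ccc(OC)cc1)C2(C)C | intermediate
24 | (2R,3R)-3-[(2R,3R)-2-(2,4-dimethoxyphenyl)-3-(3,5-dimethoxyphenyl)-4-methoxy-2,3-dihydro-1-benzofuran-6-yl]-4-methoxy-2-(4-methoxyphenyl)-6-[(E)-2-(4-methoxyphenyl)ethenyl]-2,3-dihydro-1-benzofuran | COc1ccc(/C=C/c2cc(OC)c3c(c2)O[C@@H](c2ccc(OC)cc2)[C@@H]3c2cc(OC)c3c(c2)O[C@@H](c2ccc(OC)cc2OC)[C@@H]3c2cc(OC)cc(OC)c2)cc1 | intermediate
25 | (2R,3R)-3-[(2R,3R)-2-(2,4-dihydroxyphenyl)-3-(3,5-dihydroxyphenyl)-4-hydroxy-2,3-dihydro-1-benzofuran-6-yl]-2-(4-hydroxyphenyl)-6-[(E)-2-(4-hydroxyphenyl)ethenyl]-2,3-dihydro-1-benzofuran-4-ol | Oc1ccc(/C=C/c2cc(O)c3c(c2)O[C@@H](c2ccc(O)cc2)[C@@H]3c2cc(O)c3c(c2)O[C@@H](c2ccc(O)cc2O)[C@@H]3c2cc(O)cc(O)c2)cc1 | target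

**Step count**

Total: 14 steps. Longest linear sequence: 11 steps (1, 3, 4, 5, 6, 8, 9, 10, 11, 13, 14).

**Steps most likely to fail**

1. Step 3 (Proposed new method). The chiral carboxylate may not distinguish the two faces of the stilbene carbon, and the carbene may be diverted to the methoxyarene rings. Fallback, from 2 and 5, returning at 8: the known racemic annulation with Rh2(OAc)4 in PhF at 60 °C should give 6 together with an equal amount of its mirror image, methyl (2S,3S)-2-(2,4-dimethoxyphenyl)-3-(3,5-dimethoxyphenyl)-4-oxo-2,3,4,5,6,7-hexahydro-1-benzofuran-6-carboxylate F1. The mixture is aromatised under the conditions of step 4 to 8 and methyl (2S,3S)-2-(2,4-dimethoxyphenyl)-3-(3,5-dimethoxyphenyl)-4-hydroxy-2,3-dihydro-1-benzofuran-6-carboxylate F2. The enantiomers are then separated by preparative chromatography on a chiral stationary phase (supercritical CO2/MeOH), and the route continues from 8.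

2. Step 13 (Proposed new method). The chirality of the sulfide may be transmitted poorly to C3, or the addition may lack anti selectivity, so that unit 1 forms with the wrong or a mixed configuration relative to unit 2. Fallback, from 18 and 20, returning at 24: tetrahydrothiophene and 20 in acetone give the achiral salt 1-(4-methoxybenzyl)tetrahydrothiophenium bromide F3. Its ylide (Cs2CO3, CH2Cl2/MeCN) should undergo the known trans-selective [4+1] annulation with the o-quinone methide without facial bias, giving 24 and its unit-1 stereoisomer, (2S,3S)-3-[(2R,3R)-2-(2,4-dimethoxyphenyl)-3-(3,5-dimethoxyphenyl)-4-methoxy-2,3-dihydro-1-benzofuran-6-yl]-4-methoxy-2-(4-methoxyphenyl)-6-[(E)-2-(4-methoxyphenyl)ethenyl]-2,3-dihydro-1-benzofuran F4. These are diastereomers and are separated by preparative HPLC; the route continues from 24.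

3. Step 14. The Lewis acid may ionise the benzylic C2–O1 and C2'–O1' bonds, which are activated by the para- and ortho/para-oxygenated aryl groups, leading to epimerisation, ring opening or Friedel–Crafts oligomerisation, and the eightfold cleavage may stop short. Fallback, from 24 directly to 25: the ethers are cleaved by SN2 attack of a soft nucleophile on the methyl carbons (NaSEt in large excess, DMF, 140 °C). This uses no Lewis acid, so no benzylic cation can form, and the accumulating phenoxides protect the rings from further reaction.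

**Further compounds**

F1 | step 3 | methyl (2S,3S)-2-(2,4-dimethoxyphenyl)-3-(3,5-dimethoxyphenyl)-4-oxo-2,3,4,5,6,7-hexahydro-1-benzofuran-6-carboxylate | COC(=O)C1CC(=O)C2=C(C1)O[C@H](c1ccc(OC)cc1OC)[C@H]2c1cc(OC)cc(OC)c1
F2 | step 3 | methyl (2S,3S)-2-(2,4-dimethoxyphenyl)-3-(3,5-dimethoxyphenyl)-4-hydroxy-2,3-dihydro-1-benzofuran-6-carboxylate | COC(=O)c1cc(O)c2c(c1)O[C@H](c1ccc(OC)cc1OC)[C@H]2c1cc(OC)cc(OC)c1
F3 | step 13 | 1-(4-methoxybenzyl)tetrahydrothiophenium bromide | COc1ccc(C[S+]2CCCC2)cc1.[Br-]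
F4 | step 13 | (2S,3S)-3-[(2R,3R)-2-(2,4-dimethoxyphenyl)-3-(3,5-dimethoxyphenyl)-4-methoxy-2,3-dihydro-1-benzofuran-6-yl]-4-methoxy-2-(4-methoxyphenyl)-6-[(E)-2-(4-methoxyphenyl)ethenyl]-2,3-dihydro-1-benzofuran | COc1ccc(/C=C/c2cc(OC)c3c(c2)O[C@H](c2ccc(OC)cc2)[C@H]3c2cc(OC)c3c(c2)O[C@@H](c2ccc(OC)cc2OC)[C@@H]3c2cc(OC)cc(OC)c2)cc1
F0 | step 14 | none | none
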